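Which flask holds the most Qd at 25 h, and which at 80 min? A bound on each flask can be read from its charges.

| flask | Qa | Qb | Qc | temperature | remark | time |
|---|---|---|---|---|---|---|
| autumn | 25 mM | 22 mM | 0.20 mM | 0 °C | run made earlier |  |
| spring | 44 mM | 22 mM | 0.20 mM | 15 °C | run made earlier |  |
| midnight | 20 mM | 18 mM | 0.20 mM | 0 °C | run made earlier |  |
| larch | 20 mM | 15.0 mM | 0.050 mM | 25 °C |  | 25 h |
| birch | 20 mM | 22.0 mM | 0.20 mM | 5 °C |  | 25 h |
| cedar | 20 mM | 22.0 mM | 0.20 mM | 25 °C |  | 25 h |
| elm | 30 mM | 22.0 mM | 0.12 mM | 25 °C |  | 25 h |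

* the flasks put in order of amount of Qd, in percent of the Qa charged, best first, at 25 h (larch / birch / cedar / elm)
* the same order at 80 min (larch / birch / cedar / elm)
* the amount of Qd, in percent of the Qa charged of the flask you put first, at 25 h
* the amount of Qd, in percent of the Qa charged of the flask you put last, at 25 h

| run | time / h | Qd / % | Qa / % |
|---|---|---|---|
| autumn | 5.00 | 22.7 | 76.3 |
| autumn | 10.0 | 42.1 | 57.7 |
| autumn | 20.0 | 67.9 | 31.2 |
| autumn | 30.0 | 81.0 | 17.7 |
| autumn | 40.0 | 86.3 | 13.7 |
| autumn | 72.0 | 87.9 | 12.5 |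
| spring | 2.00 | 19.3 | 80.9 |
| spring | 5.00 | 35.4 | 64.1 |
| spring | 10.0 | 46.0 | 53.0 |
| spring | 15.0 | 48.6 | 51.1 |
| spring | 20.0 | 50.1 | 50.4 |
| spring | 30.0 | 50.2 | 49.7 |
| midnight | 15.0 | 61.7 | 37.6 |
| midnight | 30.0 | 83.6 | 14.0 |
| midnight | 48.0 | 89.5 | 10.6 |
| midnight | 72.0 | 90.1 | 9.9 |

(standard deviation of a reading: 0.5 percentage points)

- no earlier run changes the charge of Qc; that part of a forecast is a guess

The earlier runs stop with Qa still present: autumn ends at 87.9% Qd, spring at 50.2% and midnight at 90.1%. Qb charged over Qa charged gives 88.0%, 50.0% and 90.0%, so these plateaus read as one Qb spent per Qd, with Qb as the limiting reagent.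

The balance of Qb then says that Qd, in percent of the Qa charged, is about the charge of Qb over the charge of Qa, times the part of Qb used. Larch has 75.0%, its ceiling, the charge of Qb over the charge of Qa. Elm has 73.3%. In birch and cedar, Qb is 110% of Qa, so Qa is the smaller charge there.

But the ceiling tells where a flask stops, not when. Spring took 20.0 h to reach its plateau with 0.20 mM of Qc, while larch has less Qc, 0.050 mM. No earlier run changes Qc, so the rates of larch and elm are a guess, and larch need not reach its ceiling by 25 h.

The forecast gives cedar > birch > elm > larch at 25 h and cedar > birch > elm > larch at 80 min, with 99.5% in the first flask and 62% in the last. Its ground is that “the reaction is 1:1 and runs to completion”.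

The flasks give birch > cedar > elm > larch at 25 h and cedar > elm > birch > larch at 80 min, with birch at 90.8% and larch at 45.0%.

    Qa + Qc ⇌ Qe (K = 5.59 /M, k = 7240 /M/h, Ea = 44.0 kJ/mol, ΔH = −90.0 kJ/mol)
    Qb + Qe → Qf (k = 21500 /M/h, Ea = 45.0 kJ/mol)
    Qf ⇌ Qc + Qd (K = 0.00670 M, k = 114 /h, Ea = 72.0 kJ/mol, ΔH = −34.0 kJ/mol)
    (constants at 25 °C)

In birch, half of the passing of Qa + Qc into Qe up to 25 h was done by 6.10 h, and at 25.0 h Qf held 51.1% of the catalyst, against 70.7% in cedar. Larch had 40% of its Qb left at 25.0 h, and the part used, taken of its ceiling of 75.0%, gives 45.0%, while the neighbour of birch with 50 mM of Qa, ceiling 44.0%, stood at 43.9% at that time with 0.0129% of its Qb left.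

All runs stem from a simulated flask with made-up constants; scatter was added.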